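The readings were computed with constants of no real substance.

**0.100 M** of partner is what this flask can consume: its solid substrate plus its protic impurity, each taken, as I assumed, one to one. I call this the partner demand. The charge of 0.100 M matches it, so the flask has no surplus and its tail should be slow.

| flask | solid substrate | partner | protic impurity | remark | time |
|---|---|---|---|---|---|
| winter | 0.034 M | 0.10 M | 0.050 M | run made earlier |  |
| noon | 0.075 M | 0.10 M | 0.050 M | run made earlier |  |
| autumn | 0.050 M | 0.10 M | 0.10 M | run made earlier |  |
| flask | 0.050 M | 0.100 M | 0.0500 M |  | 10 d |

- winter (time / d: product / %, solid substrate / %): 1.67: 62.3, 0; 3.00: 78.1, 0.2; 5.00: 88.5, 0.5; 6.00: 91.3, 0.5; 8.00: 94.4, 0.3; 10.0: 96.1, 0.3; 12.0: 97.0, 0.3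
- noon (time / d: product / %, solid substrate / %): 1.04: 23.3, 41.1; 1.67: 35.3, 28.1; 2.00: 39.9, 21.7; 3.00: 51.0, 9.5; 5.00: 63.6, 0.5; 8.00: 69.8, 0.2; 12.0: 72.6, 0.1
- autumn (time / d: product / %, solid substrate / %): 2.50: 47.5, 0; 5.00: 55.6, 0; 8.00: 56.9, 0; 10.0: 57.1, 0; 12.0: 57.3, 0.3

(readings scatter by 0.3 percentage points)

- solid substrate is a solid; its amount is given per volume of the solution
- the earlier runs were read with a standard deviation of 0.3 percentage points
- at the start none of the solid substrate is in solution

- product at 10 d, in percent of the solid substrate charged
- the change that raises the amount of product at 10 d, in percent of the solid substrate charged most ("none" if none brings more than 2 percentage points) (Saturday's / Friday's / Tuesday's / none)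
- amount of product at 10 d, in percent of the solid substrate charged, after Tuesday's

- Saturday's: doubling the amount of partner, all else as stated
- Friday's: doubling the solubility of the solid substrate, all else as stated
- Tuesday's: doubling the dissolution coefficient of the solid substrate, all else as stated

The winter run had a surplus of 0.0160 M, more than its unreacted substrate at 10.0 d, so I took its tail as nearly pseudo-first-order. I assumed that dissolved substrate and protic impurity take partner at like rates, then went round twice. The second pass added to the surplus the substrate unreacted in the winter run at 10.0 d and, as my guess, as much protic impurity.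

First pass: k = 9.75 M⁻¹ d⁻¹

Second pass: k = 8.37 M⁻¹ d⁻¹

With no surplus, partner left = 1/(1/charge + k·time) = 0.0107 M

The charges of solid substrate and protic impurity in this flask are equal, so I split that evenly, which gave my estimate of product, 89.3%.

Next I turned the settings by hand. Saturday's gives a surplus of 0.100 M, and the tail's time falls to 1.19 d, shorter than 10 d. Friday's and Tuesday's leave the demand unchanged and act on dissolution, and the noon run, with more solid substrate than this flask, read 0.5% of it as solid at 5.00 d. I put each under 2 percentage points.

The forecast gave 90%, slightly above my figure, named Saturday's as best, and gave 92.5% after Tuesday's, a gain of 2.5 points where I had put under 2 points: “Doubling the dissolution coefficient only speeds the early stage”.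

The flask gave 89.6%. Saturday's added 10 points, Friday's 1.4 points and Tuesday's 0.67 points, and after Tuesday's the flask stood at 90.3%.

    dissolved substrate + partner → product (k = 0.460 M⁻¹ h⁻¹)
    partner + protic impurity → quenched reagent (k = 0.460 M⁻¹ h⁻¹)
    solid substrate ⇌ dissolved substrate, rate k3*(cs3 - [dissolved substrate]) while solid is left; crystals form when [dissolved substrate] > cs3 (solubility = 31.0 mM, k = 0.190 h⁻¹)

The neighbouring flask, charged with 0.17 M of partner, kept the demand of 0.100 M, so the reckoning left 0.0700 M of partner over. It held 41% of its partner charge at 10 d, which is 0.0697 M, and its product stood at >99.9%.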